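**Numbering used throughout.** Ring B carbons are C1 (bears the depside carbonyl) to C6 (bears propyl). Ring A carbons are C1' (bears the carboxyl) to C6' (bears pentyl).

Compounds: 1 1-bromo-3,5-dimethoxybenzene; 2 propylmagnesium bromide; 3 1,3-dimethoxy-5-propylbenzene; 4 (2,6-dimethoxy-4-propylphenyl)lithium; 5 2-chloro-1,3-dimethoxy-5-propylbenzene; 6 2-chloro-4-iodo-1,3-dimethoxy-5-propylbenzene; 7 olivetol; 8 olivetolic acid; 9 tert-butyl 2,4-dihydroxy-6-pentylbenzoate; 10 carbon monoxide; 11 tert-butyl 4-(3-chloro-2,4-dimethoxy-6-propylbenzoyloxy)-2-hydroxy-6-pentylbenzoate; 12 the target.

## Analysis of the target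

The target 12 is a depside: two benzene rings and no further ring, joined by one aryl ester between the C1 carbonyl of ring B, a 3-chloro-2-hydroxy-4-methoxy-6-propylbenzoyl group, and O-4' of ring A, an olivetolic acid unit with the carboxyl on C1', a hydroxyl on C2' and the pentyl group on C6'. There is no stereocentre, so the problem is one of regiochemistry and chemoselectivity. The sensitive groups are the aryl ester (cleaved by hydroxide, alkoxides and amines), the β-resorcylic acid of ring A (loses CO2 on heating or in hot acid), the free phenols and the aryl chloride (lost under hydrogenolysis). The first difficulty is that the depside carbonyl sits on C1 of ring B between the C2 oxygen and the C6 propyl group, so acylating a phenol with this acid means attack at a shielded carbon. The second is that the chlorine at C3 lies between two oxygens, a position that electrophilic chlorination does not favour, and only one of those oxygens is methylated; the third is that ring A offers two hydroxyls and a carboxyl, of which only O-4' may be acylated. The strategy rests on the fact that, with the depside carbonyl carbon removed and O-2 methylated, ring B is arene 5, which has a mirror plane through its chlorine-bearing and propyl-bearing carbons. Its two open positions are therefore identical and only one iodide, 6, can form. The extra methyl group ends up ortho to the depside carbonyl, the one place from which a boron Lewis acid removes a methyl ether selectively.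

## Retrosynthetic reasoning

**12 to 11.** The O–CH3 bond at O-2 of ring B and the O–C(CH3)3 bond of the ring A ester are cut. Both can be broken by a single Lewis acid under non-basic, non-nucleophilic conditions that leave the depside ester alone. The O-2 methyl is told apart from the O-4 methyl by chelation to the neighbouring carbonyl. Going back to 11 makes ring B symmetric before the carbonyl is attached and masks the C2 phenol and the ring A carboxyl during the metal-catalysed step. The forward reaction has to cleave two alkyl–oxygen bonds and keep the 4-methoxy group and the aryl ester.

**11 to 6, 10 and 9.** Both bonds to the depside carbonyl are cut: C1–C(=O) and C(=O)–O-4'. Cutting only the C(=O)–O bond would leave an acyl carbon with two ortho substituents that has to be activated and then attacked in a crowded environment. Cutting both turns the carbonyl into 10 and moves bond formation to a metal centre, where the acyl group is built on the spot and handed to the phenoxide. Ring B is reduced to the aryl iodide 6 and the route becomes convergent. The forward reaction must choose C–I over C–Cl in 6 and O-4' over O-2' in 9.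

**6 to 5.** The C–I bond is cut. Arene 5 has only two open positions, equivalent by symmetry and activated by an ortho and a para methoxy group, so electrophilic iodination cannot give an isomer.

**5 to 3 through 4.** The C–Cl bond between the two methoxy groups is cut. An electrophilic chlorine source would attack 3 next to the propyl group. The hydrogen between the two oxygens is the most acidic on the ring, so deprotonation to 4 and trapping with a chlorine donor places the halogen where substitution would not.

**3 to 1 and 2.** The aryl–propyl bond is cut. The meta relationship of the alkyl group to both oxygens cannot be made by electrophilic alkylation, but it is already present in bromide 1. A nickel-catalysed coupling with the primary Grignard reagent 2 forms the bond directly.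

**9 to 8.** The oxygen–tert-butyl bond of the ester is cut. The forward step must put the tert-butyl group on the carboxylate oxygen without attack at the hindered acyl carbon, without alkylating either phenol and without heating 8 to the point of decarboxylation.

**8 to 7.** The C1'–carboxyl bond is cut. The forward step is an ortho-carboxylation of the resorcinol 7 at the carbon flanked by a hydroxyl and the pentyl group.

## Alternatives that were turned down

**Alternative 1:** Ring B is disconnected between C1 and C6, so the depside ester exists before ring B does. The precursor is the O-4' ester of ring A with a 3,5,7-trioxodecanoyl chain, allyl 2-hydroxy-6-pentyl-4-(3,5,7-trioxodecanoyloxy)benzoate A2. In the forward step the C2 methylene of the chain adds to the C7 ketone, and dehydration and enolisation give allyl 4-(2,4-dihydroxy-6-propylbenzoyloxy)-2-hydroxy-6-pentylbenzoate A1.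
- For: the hindered acylation never has to be done, because the ester is made on an unbranched acyl chain, and ring B with its propyl group arises in one operation. On the ester bond this plan is stronger than the chosen one.
- Against: A1 carries neither the chlorine nor the methyl ether. Chlorination would have to pick C3 of ring B over C5 and over C3' and C5' of ring A, and nothing in A1 tells these positions apart. A2 is also an aryl ester of a β-keto acid with two more ketones in the chain. Aryloxide is a good leaving group, so Claisen-type closure onto the ester carbonyl or enol lactonisation would expel ring A in competition with the aldol. The strongly basic enolate chemistry needed to assemble the triketo chain would not spare an aryl ester either.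
- Comparison: the chosen route places chlorine by lithiation between two methoxy groups and needs one operation after the key step. A1 would need O-methylation, chlorination and deallylation, each with a selectivity question.

**Alternative 2:** Ring A is disconnected at the C6'–pentyl and C1'–carboxyl bonds, both made on an aryne. 1-Fluoro-3,5-dimethoxybenzene A4 is lithiated between fluorine and a methoxy group and loses fluoride to give 3,5-dimethoxybenzyne A5. Pentyllithium A6 adds at the aryne carbon remote from the methoxy group, and the new aryllithium, now next to that methoxy group, is carboxylated to 2,4-dimethoxy-6-pentylbenzoic acid A3.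
- For: one flask, and the positions of pentyl and carboxyl are fixed by the polarisation of the aryne. On this point it is stronger than the carboxylation of 7, which has two candidate positions.
- Against: it spends its key step on the easier half of the target. Ring A is two steps from 7, whereas A3 has both oxygens as methyl ethers. To become a coupling partner it must lose both methyl groups, and the O-4' methyl, with no chelating neighbour, needs forcing conditions under which a β-resorcylic acid decarboxylates. It must then gain a carboxyl protecting group. A6 has to serve both as the base that lithiates A4 and as the nucleophile, and the aryllithium intermediates can add to A5 themselves.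
- Comparison: the depside bond, the chlorine and the hindered acylation are untouched by this idea, so a second key step would still be needed. The chosen strategy puts its key step on the bond that makes the target hard.

**Alternative 3:** Ring B is disconnected at C1–C2 and C5–C6. Allyl 4-(hex-2-ynoyloxy)-2-hydroxy-6-pentylbenzoate A8 and 2-chloro-1,3-dimethoxy-1-(trimethylsilyloxy)buta-1,3-diene A9 would combine in a [4+2] cycloaddition. The unsubstituted diene terminus bonds to the propyl-bearing alkyne carbon. Loss of the methoxy group from the former acetal carbon aromatises the adduct, and desilylation gives the allyl ester of the target, allyl 4-(3-chloro-2-hydroxy-4-methoxy-6-propylbenzoyloxy)-2-hydroxy-6-pentylbenzoate A7.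
- For: ring B appears in A7 with its final substitution, including chlorine, the free 2-hydroxyl and the 4-methoxy group. No demethylation is needed and the ester is formed on an unhindered alkynoyl chain. In the end game and in avoiding the hindered acylation it is stronger than the chosen route.
- Against: a β-alkyl ynoate is a sluggish dienophile and needs heat. A9 is a fully substituted, chlorinated silyl ketene acetal that is sensitive to moisture and acid, is hard to obtain as one geometric isomer and would not tolerate that heat well. The free 2'-hydroxyl of A8 can protonate it. A8 is also a Michael acceptor for its own phenol.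
- Comparison: the chosen route sets each ring B substituent by a reaction with only one possible outcome on a symmetric arene, reaches 6 in three steps, and uses a catalytic carbonylation from a well-studied family. Making A8 and A9 would each take several steps before an uncertain cycloaddition to A7.

Key step: step 6

Remark on the chemistry: carbon monoxide is used as the gas at atmospheric pressure, and the tert-butyl group removed in step 7 is assumed to leave as tert-butyl chloride.

## Route

Step 1
Reactants: 1 1-bromo-3,5-dimethoxybenzene; 2 propylmagnesium bromide
Product: 3 1,3-dimethoxy-5-propylbenzene
Conditions: NiCl2(dppp) (2 mol%), 2 (1.3 equiv), THF, 0 °C → reflux; aq. NH4Cl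
Reagents that add atoms: none
Why: Kumada cross-coupling: zerovalent nickel formed from NiCl2(dppp) and the Grignard reagent inserts into the C–Br bond, and transmetalation and reductive elimination form the aryl–propyl bond. The chelating dppp ligand makes reductive elimination faster than β-hydride elimination, so the propyl group should arrive unbranched, and the methyl ethers are inert.

Step 2
Reactants: 3 1,3-dimethoxy-5-propylbenzene
Product: 5 2-chloro-1,3-dimethoxy-5-propylbenzene, via (2,6-dimethoxy-4-propylphenyl)lithium 4 (not isolated)
Conditions: n-BuLi (1.2 equiv), THF, 0 °C → rt; then C2Cl6 (1.3 equiv), −78 °C → rt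
Reagents that add atoms: hexachloroethane, ClC(Cl)(Cl)C(Cl)(Cl)Cl
Why: Directed ortho-metalation: the hydrogen between the two methoxy groups is the most acidic on the ring and both oxygens hold the lithium, so 4 forms there and not beside the propyl group. Hexachloroethane then transfers electrophilic chlorine to the aryllithium.

Step 3
Reactants: 5 2-chloro-1,3-dimethoxy-5-propylbenzene
Product: 6 2-chloro-4-iodo-1,3-dimethoxy-5-propylbenzene
Conditions: NIS (1.05 equiv), TFA (0.3 equiv), MeCN, rt, dark
Reagents that add atoms: N-iodosuccinimide, O=C1CCC(=O)N1I
Why: Electrophilic aromatic iodination with acid-activated NIS: the two open positions of 5 are equivalent by symmetry and each is ortho to one methoxy group and para to the other, so only one monoiodide can form. After the first substitution the methoxy group next to iodine is flanked on both sides and twists out of conjugation, which should hold back a second iodination.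

Step 4
Reactants: 7 olivetol (5-pentylbenzene-1,3-diol)
Product: 8 olivetolic acid (2,4-dihydroxy-6-pentylbenzoic acid)
Conditions: MeOMgOCO2Me (2 M in DMF, 4 equiv), 120 °C, N2; then cold 1 M HCl
Reagents that add atoms: methyl magnesium carbonate, COC(=O)O[Mg]OC
Why: Kolbe–Schmitt-type carboxylation with a magnesium alkyl carbonate: the magnesium phenoxide of 7 is carboxylated at the carbon ortho to one oxygen and para to the other, and the product is held as a magnesium salicylate chelate that drives the equilibrium. This reagent is an established way to turn 5-alkylresorcinols into their β-resorcylic acids. Acidification is done cold because 8 loses CO2 when heated in acid.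

Step 5
Reactants: 8 olivetolic acid
Product: 9 tert-butyl 2,4-dihydroxy-6-pentylbenzoate
Conditions: O-tert-butyl-N,N'-diisopropylisourea (2.5 equiv), CH2Cl2, rt; filter off the urea
Reagents that add atoms: O-tert-butyl-N,N'-diisopropylisourea, CC(C)NC(=NC(C)C)OC(C)(C)C
Why: Esterification with an O-alkylisourea: the carboxylic acid protonates the isourea and the carboxylate takes up the tert-butyl group at oxygen, so the crowded acyl carbon of 8 is never attacked and neither strong acid nor heat is needed. The phenols are too weakly acidic to activate the reagent at room temperature, so alkylation should stop at the carboxyl group.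

Step 6
Reactants: 6 2-chloro-4-iodo-1,3-dimethoxy-5-propylbenzene; 10 carbon monoxide; 9 tert-butyl 2,4-dihydroxy-6-pentylbenzoate
Product: 11 tert-butyl 4-(3-chloro-2,4-dimethoxy-6-propylbenzoyloxy)-2-hydroxy-6-pentylbenzoate
Conditions: Pd(OAc)2 (5 mol%), Xantphos (6 mol%), NEt3 (3 equiv), CO (1 atm, balloon), 9 (1.2 equiv), toluene, 90 °C
Reagents that add atoms: none
Why: Pd(OAc)2 is reduced in the flask to zerovalent palladium carried by Xantphos, which inserts into the C–I bond of 6; the much stronger C–Cl bond, buried between two methoxy groups, should be left alone. CO then binds and the aryl group migrates onto it to give an aroyl complex of divalent palladium, a step that relieves the crowding around the aryl–palladium bond, so the ortho methoxy and propyl groups do not stand in its way. NEt3 deprotonates the 4-hydroxyl of 9, the phenoxide enters the coordination sphere, and C–O reductive elimination, favoured by the wide bite angle of Xantphos, releases ester 11 and returns zerovalent palladium, with the iodide leaving as its triethylammonium salt. The closest known reaction type is the palladium-catalysed alkoxy- and aryloxycarbonylation of aryl iodides with CO and phenols at atmospheric pressure. No ring is closed and no stereocentre is formed. The selectivity between the two hydroxyls of 9 comes from the substrate: the 2-hydroxyl is tied to the ester carbonyl by a hydrogen bond, is the less acidic one and sits beside the tert-butyl ester, while the 4-hydroxyl is para to the ester, more acidic and open on both sides. Keeping 6 as the limiting component should hold back double acylation.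

Step 7
Reactants: 11 tert-butyl 4-(3-chloro-2,4-dimethoxy-6-propylbenzoyloxy)-2-hydroxy-6-pentylbenzoate
Product: 12 4-(3-chloro-2-hydroxy-4-methoxy-6-propylbenzoyloxy)-2-hydroxy-6-pentylbenzoic acid (target)
Conditions: BCl3 (1 M in CH2Cl2, 4 equiv), CH2Cl2, −78 → 0 °C; then ice-water, work-up without heating
Reagents that add atoms: none
Why: Lewis acid dealkylation: BCl3 binds between the depside carbonyl oxygen and the neighbouring 2-methoxy oxygen of ring B, and chloride removes that methyl group by SN2 attack; the 4-methoxy group has no carbonyl partner for chelation and should stay. The tert-butyl ester, activated through the boron chelate of O-2' and its carbonyl, ionises to the tert-butyl cation, which chloride captures. Cold aqueous work-up hydrolyses the boron esters to the phenol and the acid without the heat that would decarboxylate ring A.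

## Compound list

1 | 1-bromo-3,5-dimethoxybenzene | COc1cc(Br)cc(OC)c1 | starting material
2 | propylmagnesium bromide | CCC[Mg]Br | starting material
3 | 1,3-dimethoxy-5-propylbenzene | CCCc1cc(OC)cc(OC)c1 | intermediate
4 | (2,6-dimethoxy-4-propylphenyl)lithium | CCCc1cc(OC)c([Li])c(OC)c1 | intermediate
5 | 2-chloro-1,3-dimethoxy-5-propylbenzene | CCCc1cc(OC)c(Cl)c(OC)c1 | intermediate
6 | 2-chloro-4-iodo-1,3-dimethoxy-5-propylbenzene | CCCc1cc(OC)c(Cl)c(OC)c1I | intermediate
7 | olivetol (5-pentylbenzene-1,3-diol) | CCCCCc1cc(O)cc(O)c1 | starting material
8 | olivetolic acid (2,4-dihydroxy-6-pentylbenzoic acid) | CCCCCc1cc(O)cc(O)c1C(=O)O | intermediate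
9 | tert-butyl 2,4-dihydroxy-6-pentylbenzoate | CCCCCc1cc(O)cc(O)c1C(=O)OC(C)(C)C | intermediate
10 | carbon monoxide | [C-]#[O+] | starting material
11 | tert-butyl 4-(3-chloro-2,4-dimethoxy-6-propylbenzoyloxy)-2-hydroxy-6-pentylbenzoate | CCCCCc1cc(OC(=O)c2c(CCC)cc(OC)c(Cl)c2OC)cc(O)c1C(=O)OC(C)(C)C | intermediate
12 | 4-(3-chloro-2-hydroxy-4-methoxy-6-propylbenzoyloxy)-2-hydroxy-6-pentylbenzoic acid | CCCCCc1cc(OC(=O)c2c(CCC)cc(OC)c(Cl)c2O)cc(O)c1C(=O)O | target

## Step count and risk

Total step count: 7. Longest linear sequence: 5 steps (steps 1, 2, 3, 6 and 7). Ring A is made in 2 steps (4 and 5) and joins at step 6.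

**Step 6 (key step).** The most likely failure is slow oxidative addition at an electron-rich C–I bond with two ortho substituents, with reduction of the aryl–palladium species to the arene taking over. The aroyl complex may also be captured by traces of water in place of the phenoxide, and some acylation may occur at O-2'. The fallback gives up the carbonylation and makes the ester bond by classical acylation with the most reactive acyl donor. It sets out from 6 and returns at 11. Iodine–magnesium exchange on 6 with i-PrMgCl·LiCl in THF would give (3-chloro-2,4-dimethoxy-6-propylphenyl)magnesium chloride F1. Trapping F1 with CO2 and acidifying would give 3-chloro-2,4-dimethoxy-6-propylbenzoic acid F2. Oxalyl chloride with a trace of DMF would convert F2 into 3-chloro-2,4-dimethoxy-6-propylbenzoyl chloride F3. Reaction of F3 with 9, NEt3 and a catalytic amount of DMAP in CH2Cl2 should acylate the more acidic 4-hydroxyl and give 11. The sequence thus runs from 6 through F1, F2 and F3 to 11.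

**Step 7.** The excess of Lewis acid needed for the ester may also begin to remove the 4-methoxy group. The tert-butyl cation may alkylate ring A, and the free acid may decarboxylate during work-up. The fallback separates the two unmaskings so that each reagent does one job. It sets out from 11 and returns at 12. TFA in CH2Cl2 at 0 °C to room temperature would remove only the tert-butyl group and give 4-(3-chloro-2,4-dimethoxy-6-propylbenzoyloxy)-2-hydroxy-6-pentylbenzoic acid F4. A small excess of BCl3 at −78 °C would then cleave only the chelated 2-methoxy group of F4 and give 12. The sequence thus runs from 11 through F4 to 12.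

**Step 4.** Carboxylation may occur in part at the carbon between the two hydroxyls and not next to the pentyl group, and the product may lose CO2 again on acidic work-up. The fallback fixes the position by halogenation and halogen–metal exchange. It sets out from 7 and returns at 8. Benzyl bromide and K2CO3 in DMF would give 1,3-bis(benzyloxy)-5-pentylbenzene F5. NBS in MeCN should brominate F5 para to one benzyloxy group, next to the pentyl chain, and give 1,5-bis(benzyloxy)-2-bromo-3-pentylbenzene F6. Bromine–lithium exchange on F6 with n-BuLi at −78 °C would give [2,4-bis(benzyloxy)-6-pentylphenyl]lithium F7. CO2 and acidification would convert F7 into 2,4-bis(benzyloxy)-6-pentylbenzoic acid F8. Hydrogenolysis of F8 over Pd/C in ethyl acetate would give 8. The sequence thus runs from 7 through F5, F6, F7 and F8 to 8.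

**Step 5.** The tert-butyl group may be transferred to a phenol oxygen or to the electron-rich ring, and 8 may decarboxylate before it is esterified. The fallback installs the tert-butyl ester as a whole unit on carbon, so the free hydroxy acid is never handled. It sets out from 7 and returns at 9. Compound 7 would be taken through 1,3-bis(benzyloxy)-5-pentylbenzene F5 and 1,5-bis(benzyloxy)-2-bromo-3-pentylbenzene F6 to [2,4-bis(benzyloxy)-6-pentylphenyl]lithium F7, as described for step 4. F7 would be quenched with Boc2O at −78 °C to give tert-butyl 2,4-bis(benzyloxy)-6-pentylbenzoate F9. Hydrogenolysis of F9 over Pd/C in ethyl acetate would remove both benzyl groups, leave the tert-butyl ester and give 9. The sequence thus runs from 7 through F5, F6, F7 and F9 to 9.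

## Further compounds

F1 | step 6 | (3-chloro-2,4-dimethoxy-6-propylphenyl)magnesium chloride | CCCc1cc(OC)c(Cl)c(OC)c1[Mg]Cl
F2 | step 6 | 3-chloro-2,4-dimethoxy-6-propylbenzoic acid | CCCc1cc(OC)c(Cl)c(OC)c1C(=O)O
F3 | step 6 | 3-chloro-2,4-dimethoxy-6-propylbenzoyl chloride | CCCc1cc(OC)c(Cl)c(OC)c1C(=O)Cl
F4 | step 7 | 4-(3-chloro-2,4-dimethoxy-6-propylbenzoyloxy)-2-hydroxy-6-pentylbenzoic acid | CCCCCc1cc(OC(=O)c2c(CCC)cc(OC)c(Cl)c2OC)cc(O)c1C(=O)O
F5 | step 4 | 1,3-bis(benzyloxy)-5-pentylbenzene | CCCCCc1cc(OCc2ccccc2)cc(OCc2ccccc2)c1
F6 | step 4 | 1,5-bis(benzyloxy)-2-bromo-3-pentylbenzene | CCCCCc1cc(OCc2ccccc2)cc(OCc2ccccc2)c1Br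
F7 | step 4 | [2,4-bis(benzyloxy)-6-pentylphenyl]lithium | CCCCCc1cc(OCc2ccccc2)cc(OCc2ccccc2)c1[Li]
F8 | step 4 | 2,4-bis(benzyloxy)-6-pentylbenzoic acid | CCCCCc1cc(OCc2ccccc2)cc(OCc2ccccc2)c1C(=O)O
F9 | step 5 | tert-butyl 2,4-bis(benzyloxy)-6-pentylbenzoate | CCCCCc1cc(OCc2ccccc2)cc(OCc2ccccc2)c1C(=O)OC(C)(C)C
A1 | alternative 1 | allyl 4-(2,4-dihydroxy-6-propylbenzoyloxy)-2-hydroxy-6-pentylbenzoate | CCCCCc1cc(OC(=O)c2c(CCC)cc(O)cc2O)cc(O)c1C(=O)OCC=C
A2 | alternative 1 | allyl 2-hydroxy-6-pentyl-4-(3,5,7-trioxodecanoyloxy)benzoate | CCCCCc1cc(OC(=O)CC(=O)CC(=O)CC(=O)CCC)cc(O)c1C(=O)OCC=C
A3 | alternative 2 | 2,4-dimethoxy-6-pentylbenzoic acid | CCCCCc1cc(OC)cc(OC)c1C(=O)O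
A4 | alternative 2 | 1-fluoro-3,5-dimethoxybenzene | COc1cc(F)cc(OC)c1
A5 | alternative 2 | 3,5-dimethoxybenzyne | COC1=CC(OC)=CC#C1
A6 | alternative 2 | pentyllithium | CCCCC[Li]
A7 | alternative 3 | allyl 4-(3-chloro-2-hydroxy-4-methoxy-6-propylbenzoyloxy)-2-hydroxy-6-pentylbenzoate | CCCCCc1cc(OC(=O)c2c(CCC)cc(OC)c(Cl)c2O)cc(O)c1C(=O)OCC=C
A8 | alternative 3 | allyl 4-(hex-2-ynoyloxy)-2-hydroxy-6-pentylbenzoate | CCCCCc1cc(OC(=O)C#CCCC)cc(O)c1C(=O)OCC=C
A9 | alternative 3 | 2-chloro-1,3-dimethoxy-1-(trimethylsilyloxy)buta-1,3-diene (double-bond geometry not defined) | C=C(OC)C(Cl)=C(OC)O[Si](C)(C)C
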